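**Plan** (ring A = catechol ring C4a–C8a, ring B = carbocycle C1–C4, ring C = pyranone O1′/C2′–C6′; target numbering is used for all intermediates)
1. Retrosynthesis removes the four O‑methyl groups, takes the C6′ carboxyl back to an acetal, then opens ring C at O1′–C6′ and C4′–C5′.
2. This cut is possible because ring C carries ring B (through C1) at C4′, the carboxyl carbon at C6′ and only hydrogen at C3′ and C5′: the pattern left when a C1 alkynoic acid (C2′, C3′, C4′) and a terminal alkyne (C5′, C6′) are joined by acid addition and 6‑endo closure.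
3. The alkynoic acid is traced to a propargylic alcohol; ring B is cut at C4–C4a (arene alkylation), C3–C4 (formylation), C2–C3 (malonate alkylation) and C1–C2 (propargylic substitution), back to 3,4‑dimethoxybenzaldehyde.
4. Forward: the chain C1–C2–C3–C4 is built on ring A, acid closes ring B, the gold cascade builds ring C, and oxidation and deprotection finish the target.
5. C1 is set by a ligand‑controlled copper‑catalysed propargylic substitution; C2 is set by equilibration to the trans (1R,2S) diester under control of C1; no base is used once the alkynoic acid exists, because C1–H is then γ to a carbonyl.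

Key step: step 9

Assumption: the ligand antipode used in step 2 is the one that delivers the R centre at C1; the sense of induction is checked on first use and the other antipode is taken if needed.

Step 1
Reactants: 1 3,4-dimethoxybenzaldehyde; 2 ethynylmagnesium bromide
Product: 4 rac-1-(3,4-dimethoxyphenyl)prop-2-yn-1-yl acetate, via bromomagnesium alkoxide 3 (not isolated)
Conditions: 2 (1.2 equiv), THF, 0 °C; then Ac2O (1.5 equiv), 0 °C to rt
Reagents that add atoms: acetic anhydride, CC(=O)OC(C)=O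
Why: Grignard 1,2-addition of the acetylide to the aldehyde and O-acylation of the alkoxide in the same flask should give the racemic propargylic acetate, whose centre need not be controlled because step 2 is stereoconvergent.

Step 2
Reactants: 4 rac-1-(3,4-dimethoxyphenyl)prop-2-yn-1-yl acetate; 5 tert-butyl methyl malonate
Product: 6 tert-butyl methyl 2-[(1R)-1-(3,4-dimethoxyphenyl)prop-2-yn-1-yl]malonate (both epimers at the malonate carbon)
Conditions: [Cu(MeCN)4]BF4 (5 mol%), chiral tridentate P,N,N ketimine ligand (5.5 mol%), iPr2NEt (1.2 equiv), 5 (1.5 equiv), MeOH, −20 °C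
Reagents that add atoms: none
Why: In this copper-catalysed asymmetric propargylic substitution the monovalent copper acetylide of 4 loses acetate to a copper allenylidene and the malonate attacks its γ carbon on the face left open by the chiral ligand, which sets C1 (R) whatever the configuration of 4, while the malonate carbon remains an inconsequential epimer mixture.

Step 3
Reactants: 6 tert-butyl methyl 2-[(1R)-1-(3,4-dimethoxyphenyl)prop-2-yn-1-yl]malonate; 7 methyl bromoacetate
Product: 8 tert-butyl methyl 2-[(1R)-1-(3,4-dimethoxyphenyl)prop-2-yn-1-yl]-2-(2-methoxy-2-oxoethyl)malonate (both epimers at the quaternary carbon)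
Conditions: NaH (1.1 equiv), THF/DMF, 0 °C; then 7 (1.3 equiv), rt
Reagents that add atoms: none
Why: Malonic ester alkylation (SN2) of the sodium enolate with a reactive α-bromo ester should form C2–C3 and make C2 quaternary, which blocks enolisation at C2 in the later base steps, while C1–H is not acidic under these conditions.

Step 4
Reactants: 8 tert-butyl methyl 2-[(1R)-1-(3,4-dimethoxyphenyl)prop-2-yn-1-yl]-2-(2-methoxy-2-oxoethyl)malonate; 9 methyl formate
Product: 11 tert-butyl methyl 2-[(1R)-1-(3,4-dimethoxyphenyl)prop-2-yn-1-yl]-2-[(E)-1,3-dimethoxy-3-oxoprop-1-en-2-yl]malonate (both epimers at the quaternary carbon), via sodium enolate 10 (not isolated)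
Conditions: NaH (1.3 equiv), 9 (10 equiv), MeOH (cat.), THF, 0 °C to rt; then Me2SO4 (2 equiv), DMF, rt
Reagents that add atoms: dimethyl sulfate, COS(=O)(=O)OC
Why: Crossed Claisen condensation at the only enolisable position (the C3 methylene), driven by formation of the stabilised formyl ester enolate, followed by O-methylation of that hindered enolate, should install C4 as a β-methoxyacrylate that masks the aldehyde and leaves no acidic C–H or O–H for step 5 (the alkene geometry is lost in step 6).

Step 5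
Reactants: 11 tert-butyl methyl 2-[(1R)-1-(3,4-dimethoxyphenyl)prop-2-yn-1-yl]-2-[(E)-1,3-dimethoxy-3-oxoprop-1-en-2-yl]malonate; 12 formaldehyde (used as paraformaldehyde)
Product: 14 tert-butyl methyl 2-[(1S)-1-(3,4-dimethoxyphenyl)-4-hydroxybut-2-yn-1-yl]-2-[(E)-1,3-dimethoxy-3-oxoprop-1-en-2-yl]malonate (both epimers at the quaternary carbon; C1 unchanged in space; S by priority only), via lithium acetylide 13 (not isolated)
Conditions: lithium diisopropylamide (1.05 equiv), THF, −78 °C; then (CH2O)n (5 equiv), −78 °C to rt; aq NH4Cl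
Reagents that add atoms: none
Why: Deprotonation of the terminal alkyne, the only C–H of pKa below about 30 in 11, and addition of the lithium acetylide to formaldehyde (acetylide hydroxymethylation) should bring in the future C2′ carbon as an alcohol that tolerates the acid of step 6 and the base of step 7.

Step 6
Reactants: 14 tert-butyl methyl 2-[(1S)-1-(3,4-dimethoxyphenyl)-4-hydroxybut-2-yn-1-yl]-2-[(E)-1,3-dimethoxy-3-oxoprop-1-en-2-yl]malonate
Product: 16 dimethyl (1R)-1-(3-hydroxyprop-1-yn-1-yl)-6,7-dimethoxy-1,2-dihydronaphthalene-2,3-dicarboxylate (cis/trans mixture at C2), via ring B malonic half acid 15 (not isolated)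
Conditions: CF3CO2H/CH2Cl2, MeSO3H (2 equiv), 0 °C to rt; then PhMe, 100 °C; MeOH/aq NaHCO3 work-up
Reagents that add atoms: none
Why: Intramolecular Friedel–Crafts alkylation by the O-protonated β-methoxyacrylate at the arene carbon para to a methoxy group (future C4a), with loss of methanol, should close ring B as the 3,4-alkene in the manner of the classical cyclodehydration of α-formyl esters onto veratryl rings, while the same acid cleaves the tert-butyl ester and the malonic half acid loses CO2 on heating, the C2 hydrogen arriving without facial control.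

Step 7
Reactants: 16 dimethyl (1R)-1-(3-hydroxyprop-1-yn-1-yl)-6,7-dimethoxy-1,2-dihydronaphthalene-2,3-dicarboxylate (cis/trans mixture at C2)
Product: 17 dimethyl (1R,2S)-1-(3-hydroxyprop-1-yn-1-yl)-6,7-dimethoxy-1,2-dihydronaphthalene-2,3-dicarboxylate
Conditions: NaOMe (0.2 equiv), MeOH, 0 °C, argon; AcOH quench
Reagents that add atoms: none
Why: Base-mediated epimerisation through the C2 ester dienolate should funnel the mixture into the thermodynamically favoured trans diester, in which the C1 alkynyl and C2 ester groups are both pseudoaxial (no peri strain with H8, no eclipsing with the C3 ester), so C2 is set relative to C1; methoxide matches the methyl esters, reprotonation at C2 should outrun protonation at C4, and C1–H is not acidic in this isomer.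

Step 8
Reactants: 17 dimethyl (1R,2S)-1-(3-hydroxyprop-1-yn-1-yl)-6,7-dimethoxy-1,2-dihydronaphthalene-2,3-dicarboxylate
Product: 19 3-[(1R,2S)-6,7-dimethoxy-2,3-bis(methoxycarbonyl)-1,2-dihydronaphthalen-1-yl]prop-2-ynoic acid, via ynal 18 (not isolated)
Conditions: TEMPO (0.2 equiv), PhI(OAc)2 (2.5 equiv), MeCN/H2O, rt
Reagents that add atoms: water, O
Why: Oxoammonium (TEMPO) oxidation of the primary propargylic alcohol to the ynal and of its hydrate to the acid runs at neutral to weakly acidic pH, so neither the γ hydrogen at C1 nor C2–H should be exchanged.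

Step 9
Reactants: 19 3-[(1R,2S)-6,7-dimethoxy-2,3-bis(methoxycarbonyl)-1,2-dihydronaphthalen-1-yl]prop-2-ynoic acid; 20 3,3-diethoxyprop-1-yne
Product: 22 dimethyl (1R,2S)-1-[6-(diethoxymethyl)-2-oxo-2H-pyran-4-yl]-6,7-dimethoxy-1,2-dihydronaphthalene-2,3-dicarboxylate, via enol ester 21 (not isolated)
Conditions: Ph3PAuCl (5 mol%), AgOTf (5 mol%), 20 (3 equiv), CH2Cl2, rt
Reagents that add atoms: none
Why: This is the known gold-catalysed two-component α-pyrone synthesis from a propiolic acid and a terminal alkyne (enol ester formation, then cycloisomerisation). Monovalent gold first activates 20 so that the carboxyl oxygen of 19 adds at the internal carbon in the Markovnikov sense (O1′–C6′), and protodeauration gives enol ester 21. Gold then activates the ynoate, and the enol ester CH2 attacks the alkyne carbon attached to C1 (C4′–C5′) in a 6-endo-dig closure of ring C; loss of H5′ from the C6′ oxocarbenium ion and protodeauration at C3′ give the aromatic lactone. No stereocentre is formed, and C1 and C2 should stay untouched because the medium is neutral to weakly acidic. The step needs Markovnikov addition (secured by the terminal alkyne, with an excess of 20 to offset its low nucleophilicity), 6-endo over 5-exo closure (secured by the ynoate polarisation, which makes the β carbon the electrophilic one) and no attack of the C2 ester carbonyl on the alkyne, which the trans-diaxial placement of the C1 alkyne and the C2 methyl ester keeps out of reach.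

Step 10
Reactants: 22 dimethyl (1R,2S)-1-[6-(diethoxymethyl)-2-oxo-2H-pyran-4-yl]-6,7-dimethoxy-1,2-dihydronaphthalene-2,3-dicarboxylate
Product: 23 dimethyl (1R,2S)-1-(6-formyl-2-oxo-2H-pyran-4-yl)-6,7-dimethoxy-1,2-dihydronaphthalene-2,3-dicarboxylate
Conditions: HCO2H/H2O, 40 °C
Reagents that add atoms: water, O
Why: Acid-catalysed acetal hydrolysis should free the C6′ aldehyde without touching the methyl esters, the lactone or the two stereocentres, since no base is present.

Step 11
Reactants: 23 dimethyl (1R,2S)-1-(6-formyl-2-oxo-2H-pyran-4-yl)-6,7-dimethoxy-1,2-dihydronaphthalene-2,3-dicarboxylate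
Product: 24 4-[(1R,2S)-6,7-dimethoxy-2,3-bis(methoxycarbonyl)-1,2-dihydronaphthalen-1-yl]-2-oxo-2H-pyran-6-carboxylic acid
Conditions: NaClO2, NaH2PO4, 2-methylbut-2-ene, t-BuOH/H2O, 0 °C to rt
Reagents that add atoms: sodium chlorite, [Na+].[O-]Cl=O
Why: Pinnick oxidation should convert the aldehyde into the C6′ carboxylic acid at about pH 4, with the alkene scavenger trapping HOCl so that the electron-rich arene and both stereocentres are left alone.

Step 12
Reactants: 24 4-[(1R,2S)-6,7-dimethoxy-2,3-bis(methoxycarbonyl)-1,2-dihydronaphthalen-1-yl]-2-oxo-2H-pyran-6-carboxylic acid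
Product: 25 4-[(1R,2S)-6,7-dihydroxy-2,3-bis(methoxycarbonyl)-1,2-dihydronaphthalen-1-yl]-2-oxo-2H-pyran-6-carboxylic acid
Conditions: BBr3 (8 equiv), CH2Cl2, −78 to 0 °C; then H2O
Reagents that add atoms: none
Why: Lewis acid-mediated aryl methyl ether cleavage (bromide attack on the boron-bound O–CH3) should unveil the catechol under non-basic conditions that 2-pyranones tolerate, and any methyl ester cleaved here converges in step 13.

Step 13
Reactants: 25 4-[(1R,2S)-6,7-dihydroxy-2,3-bis(methoxycarbonyl)-1,2-dihydronaphthalen-1-yl]-2-oxo-2H-pyran-6-carboxylic acid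
Product: 26 (1R,2S)-1-(6-carboxy-2-oxo-2H-pyran-4-yl)-6,7-dihydroxy-1,2-dihydronaphthalene-2,3-dicarboxylic acid
Conditions: 6 M HCl (aq)/1,4-dioxane, 80 °C, argon
Reagents that add atoms: water, O
Why: Acid-catalysed ester hydrolysis should free the C2 and C3 carboxylic acids while avoiding hydroxide, which would open the pyranone and enolise C1 and C2.

**Compound list**

1 | 3,4-dimethoxybenzaldehyde | COc1ccc(C=O)cc1OC | starting material
2 | ethynylmagnesium bromide | C#C[Mg]Br | starting material
3 | bromomagnesium 1-(3,4-dimethoxyphenyl)prop-2-yn-1-olate (racemic) | C#CC(O[Mg]Br)c1ccc(OC)c(OC)c1 | intermediate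
4 | rac-1-(3,4-dimethoxyphenyl)prop-2-yn-1-yl acetate | C#CC(OC(C)=O)c1ccc(OC)c(OC)c1 | intermediate
5 | tert-butyl methyl malonate | COC(=O)CC(=O)OC(C)(C)C | starting material
6 | tert-butyl methyl 2-[(1R)-1-(3,4-dimethoxyphenyl)prop-2-yn-1-yl]malonate (both epimers at the malonate carbon) | COc1ccc(cc1OC)[C@@H](C#C)C(C(=O)OC)C(=O)OC(C)(C)C | intermediate
7 | methyl bromoacetate | COC(=O)CBr | starting material
8 | tert-butyl methyl 2-[(1R)-1-(3,4-dimethoxyphenyl)prop-2-yn-1-yl]-2-(2-methoxy-2-oxoethyl)malonate (both epimers at the quaternary carbon) | COc1ccc(cc1OC)[C@@H](C#C)C(CC(=O)OC)(C(=O)OC)C(=O)OC(C)(C)C | intermediate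
9 | methyl formate | COC=O | starting material
10 | sodium enolate of tert-butyl methyl 2-[(1R)-1-(3,4-dimethoxyphenyl)prop-2-yn-1-yl]-2-(1-methoxy-1,3-dioxopropan-2-yl)malonate | COc1ccc(cc1OC)[C@@H](C#C)C(C(=O)OC)(C(=O)OC(C)(C)C)C(=C[O-])C(=O)OC.[Na+] | intermediate
11 | tert-butyl methyl 2-[(1R)-1-(3,4-dimethoxyphenyl)prop-2-yn-1-yl]-2-[(E)-1,3-dimethoxy-3-oxoprop-1-en-2-yl]malonate (both epimers at the quaternary carbon) | COc1ccc(cc1OC)[C@@H](C#C)C(C(=O)OC)(C(=O)OC(C)(C)C)/C(=C\OC)C(=O)OC | intermediate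
12 | formaldehyde (used as paraformaldehyde) | C=O | starting material
13 | lithium acetylide of 11 | COc1ccc(cc1OC)[C@@H](C#C[Li])C(C(=O)OC)(C(=O)OC(C)(C)C)/C(=C\OC)C(=O)OC | intermediate
14 | tert-butyl methyl 2-[(1S)-1-(3,4-dimethoxyphenyl)-4-hydroxybut-2-yn-1-yl]-2-[(E)-1,3-dimethoxy-3-oxoprop-1-en-2-yl]malonate (both epimers at the quaternary carbon) | COc1ccc(cc1OC)[C@@H](C#CCO)C(C(=O)OC)(C(=O)OC(C)(C)C)/C(=C\OC)C(=O)OC | intermediate
15 | (1R)-1-(3-hydroxyprop-1-yn-1-yl)-6,7-dimethoxy-2,3-bis(methoxycarbonyl)-1,2-dihydronaphthalene-2-carboxylic acid (both C2 epimers) | COC(=O)C1=Cc2cc(OC)c(OC)cc2[C@@H](C#CCO)C1(C(=O)O)C(=O)OC | intermediate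
16 | dimethyl (1R)-1-(3-hydroxyprop-1-yn-1-yl)-6,7-dimethoxy-1,2-dihydronaphthalene-2,3-dicarboxylate (cis/trans mixture at C2) | COC(=O)C1=Cc2cc(OC)c(OC)cc2[C@@H](C#CCO)C1C(=O)OC | intermediate
17 | dimethyl (1R,2S)-1-(3-hydroxyprop-1-yn-1-yl)-6,7-dimethoxy-1,2-dihydronaphthalene-2,3-dicarboxylate | COC(=O)C1=Cc2cc(OC)c(OC)cc2[C@@H](C#CCO)[C@@H]1C(=O)OC | intermediate
18 | dimethyl (1R,2S)-6,7-dimethoxy-1-(3-oxoprop-1-yn-1-yl)-1,2-dihydronaphthalene-2,3-dicarboxylate | COC(=O)C1=Cc2cc(OC)c(OC)cc2[C@@H](C#CC=O)[C@@H]1C(=O)OC | intermediate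
19 | 3-[(1R,2S)-6,7-dimethoxy-2,3-bis(methoxycarbonyl)-1,2-dihydronaphthalen-1-yl]prop-2-ynoic acid | COC(=O)C1=Cc2cc(OC)c(OC)cc2[C@@H](C#CC(=O)O)[C@@H]1C(=O)OC | intermediate
20 | 3,3-diethoxyprop-1-yne | C#CC(OCC)OCC | starting material
21 | 3,3-diethoxyprop-1-en-2-yl 3-[(1R,2S)-6,7-dimethoxy-2,3-bis(methoxycarbonyl)-1,2-dihydronaphthalen-1-yl]prop-2-ynoate | COC(=O)C1=Cc2cc(OC)c(OC)cc2[C@@H](C#CC(=O)OC(=C)C(OCC)OCC)[C@@H]1C(=O)OC | intermediate
22 | dimethyl (1R,2S)-1-[6-(diethoxymethyl)-2-oxo-2H-pyran-4-yl]-6,7-dimethoxy-1,2-dihydronaphthalene-2,3-dicarboxylate | COC(=O)C1=Cc2cc(OC)c(OC)cc2[C@@H](c2cc(C(OCC)OCC)oc(=O)c2)[C@@H]1C(=O)OC | intermediate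
23 | dimethyl (1R,2S)-1-(6-formyl-2-oxo-2H-pyran-4-yl)-6,7-dimethoxy-1,2-dihydronaphthalene-2,3-dicarboxylate | COC(=O)C1=Cc2cc(OC)c(OC)cc2[C@@H](c2cc(C=O)oc(=O)c2)[C@@H]1C(=O)OC | intermediate
24 | 4-[(1R,2S)-6,7-dimethoxy-2,3-bis(methoxycarbonyl)-1,2-dihydronaphthalen-1-yl]-2-oxo-2H-pyran-6-carboxylic acid | COC(=O)C1=Cc2cc(OC)c(OC)cc2[C@@H](c2cc(C(=O)O)oc(=O)c2)[C@@H]1C(=O)OC | intermediate
25 | 4-[(1R,2S)-6,7-dihydroxy-2,3-bis(methoxycarbonyl)-1,2-dihydronaphthalen-1-yl]-2-oxo-2H-pyran-6-carboxylic acid | COC(=O)C1=Cc2cc(O)c(O)cc2[C@@H](c2cc(C(=O)O)oc(=O)c2)[C@@H]1C(=O)OC | intermediate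
26 | (1R,2S)-1-(6-carboxy-2-oxo-2H-pyran-4-yl)-6,7-dihydroxy-1,2-dihydronaphthalene-2,3-dicarboxylic acid | O=C(O)C1=Cc2cc(O)c(O)cc2[C@@H](c2cc(C(=O)O)oc(=O)c2)[C@@H]1C(=O)O | target

Total step count: 13. Longest linear sequence: 13 steps (1 to 26).

**Steps most likely to fail**

Step 9 (key step). The carboxylic acid may add too slowly to the acetal alkyne, whose two oxygens withdraw electron density from the future C6′. The 6-endo closure suffers from the same deactivation, so acetal exchange with the acid or slow decomposition of 19 could take over. Fallback: setting out from 19, the same gold-catalysed union is run with the less deactivated tert-butyl(diphenyl)(prop-2-yn-1-yloxy)silane. This should give dimethyl (1R,2S)-1-[6-({[tert-butyl(diphenyl)silyl]oxy}methyl)-2-oxo-2H-pyran-4-yl]-6,7-dimethoxy-1,2-dihydronaphthalene-2,3-dicarboxylate F1. HF·pyridine in THF then frees dimethyl (1R,2S)-1-[6-(hydroxymethyl)-2-oxo-2H-pyran-4-yl]-6,7-dimethoxy-1,2-dihydronaphthalene-2,3-dicarboxylate F2. TEMPO/PhI(OAc)2 in MeCN/H2O oxidises it to the acid, and the route is rejoined at 24 (22 and 23 are bypassed).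

Step 4. Condensation at a methylene flanked by a quaternary carbon may stall, and methoxide may instead strip an ester from the malonate by retro-Claisen cleavage. Fallback: setting out from 8, C4 is brought in without alkoxide by heating with tert-butoxybis(dimethylamino)methane (aminomethylenation). This should give tert-butyl methyl 2-[(1R)-1-(3,4-dimethoxyphenyl)prop-2-yn-1-yl]-2-[(E)-1-(dimethylamino)-3-methoxy-3-oxoprop-1-en-2-yl]malonate F3. Lithium diisopropylamide and paraformaldehyde, as in step 5, then give tert-butyl methyl 2-[(1S)-1-(3,4-dimethoxyphenyl)-4-hydroxybut-2-yn-1-yl]-2-[(E)-1-(dimethylamino)-3-methoxy-3-oxoprop-1-en-2-yl]malonate F4. Under the acid and heat of step 6 the derived iminium ion, a stronger electrophile than the protonated enol ether, should close ring B with loss of dimethylamine, pass through 15 and rejoin the route at 16.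

Step 2. The electron-rich acetate may ionise without the catalyst, and capture of the free propargylic cation by methanol or malonate outside ligand control would lower the enantiomeric purity at C1. Fallback: setting out from 1, Knoevenagel condensation with 2,2-dimethyl-1,3-dioxane-4,6-dione gives 5-(3,4-dimethoxybenzylidene)-2,2-dimethyl-1,3-dioxane-4,6-dione F5. Rhodium-catalysed asymmetric conjugate alkynylation with ethynyltrimethylsilane ([Rh(OAc)(C2H4)2]2, chiral biaryl bisphosphine, aqueous dioxane) sets C1 and gives 5-[(1S)-1-(3,4-dimethoxyphenyl)-3-(trimethylsilyl)prop-2-yn-1-yl]-2,2-dimethyl-1,3-dioxane-4,6-dione F6; this is the same spatial arrangement as in 6, the descriptor changing by priority only. Heating in tert-butanol opens the dioxanedione to 3-tert-butoxy-2-[(1S)-1-(3,4-dimethoxyphenyl)-3-(trimethylsilyl)prop-2-yn-1-yl]-3-oxopropanoic acid F7. Me3SiCHN2 in MeOH/PhMe gives tert-butyl methyl 2-[(1S)-1-(3,4-dimethoxyphenyl)-3-(trimethylsilyl)prop-2-yn-1-yl]malonate F8, and K2CO3 in MeOH removes the alkynyl silyl group to rejoin the route at 6.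

**Further compounds**

F1 | step 9 | dimethyl (1R,2S)-1-[6-({[tert-butyl(diphenyl)silyl]oxy}methyl)-2-oxo-2H-pyran-4-yl]-6,7-dimethoxy-1,2-dihydronaphthalene-2,3-dicarboxylate | COC(=O)C1=Cc2cc(OC)c(OC)cc2[C@@H](c2cc(CO[Si](c3ccccc3)(c3ccccc3)C(C)(C)C)oc(=O)c2)[C@@H]1C(=O)OC
F2 | step 9 | dimethyl (1R,2S)-1-[6-(hydroxymethyl)-2-oxo-2H-pyran-4-yl]-6,7-dimethoxy-1,2-dihydronaphthalene-2,3-dicarboxylate | COC(=O)C1=Cc2cc(OC)c(OC)cc2[C@@H](c2cc(CO)oc(=O)c2)[C@@H]1C(=O)OC
F3 | step 4 | tert-butyl methyl 2-[(1R)-1-(3,4-dimethoxyphenyl)prop-2-yn-1-yl]-2-[(E)-1-(dimethylamino)-3-methoxy-3-oxoprop-1-en-2-yl]malonate | COc1ccc(cc1OC)[C@@H](C#C)C(C(=O)OC)(C(=O)OC(C)(C)C)/C(=C\N(C)C)C(=O)OC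
F4 | step 4 | tert-butyl methyl 2-[(1S)-1-(3,4-dimethoxyphenyl)-4-hydroxybut-2-yn-1-yl]-2-[(E)-1-(dimethylamino)-3-methoxy-3-oxoprop-1-en-2-yl]malonate | COc1ccc(cc1OC)[C@@H](C#CCO)C(C(=O)OC)(C(=O)OC(C)(C)C)/C(=C\N(C)C)C(=O)OC
F5 | step 2 | 5-(3,4-dimethoxybenzylidene)-2,2-dimethyl-1,3-dioxane-4,6-dione | COc1ccc(C=C2C(=O)OC(C)(C)OC2=O)cc1OC
F6 | step 2 | 5-[(1S)-1-(3,4-dimethoxyphenyl)-3-(trimethylsilyl)prop-2-yn-1-yl]-2,2-dimethyl-1,3-dioxane-4,6-dione | COc1ccc(cc1OC)[C@@H](C#C[Si](C)(C)C)C1C(=O)OC(C)(C)OC1=O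
F7 | step 2 | 3-tert-butoxy-2-[(1S)-1-(3,4-dimethoxyphenyl)-3-(trimethylsilyl)prop-2-yn-1-yl]-3-oxopropanoic acid | COc1ccc(cc1OC)[C@@H](C#C[Si](C)(C)C)C(C(=O)O)C(=O)OC(C)(C)C
F8 | step 2 | tert-butyl methyl 2-[(1S)-1-(3,4-dimethoxyphenyl)-3-(trimethylsilyl)prop-2-yn-1-yl]malonate | COc1ccc(cc1OC)[C@@H](C#C[Si](C)(C)C)C(C(=O)OC)C(=O)OC(C)(C)C
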